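**Retrosynthetic overview**
- 11 ⇒ 10 ⇒ 9 ⇒ 8: the benzyl ethers on O5 and O4' are removed last. The sulfate is put on O7 when that is the only free phenol, and O7 is freed from the MOM acetal of flavone 8.
- 8 ⇒ 7: ring C is opened at O1–C8a. This leaves an acyclic 1,3-diketone whose ring A still carries hydrogen on C8a, and the forward step is an anodic C–H/O–H coupling.
- Feature used: ring A has its three oxygens on the adjacent carbons C5, C6 and C7. The C8a–H next to the acyl-bearing C4a is therefore para to the C6 methoxy group, and it is the only ring A C–H that the oxygen on C2 can reach through a six-membered ring.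
- 7 ⇒ 5 + 6: a Claisen condensation makes the C2–C3 bond. 5 ⇒ 1 by capping O4, O3 and O2 of gallacetophenone (later O7, O6, O5) one after the other.
- Ring order: rings A and B are bought, and ring C is the only ring formed (step 5).

Key step: step 5

Assumption: the target is achiral; sulfate monoesters 10 and 11 are drawn as free hydrogen sulfates as in the target SMILES but are handled as sodium salts, and the acid form of 11 is released only at the very end by cold H+ exchange.

**Step 1**
Reactants: 1 gallacetophenone (2',3',4'-trihydroxyacetophenone); 2 chloromethyl methyl ether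
Product: 3 1-[2,3-dihydroxy-4-(methoxymethoxy)phenyl]ethan-1-one
Conditions: MOMCl (1.0 equiv), K2CO3 (1.0 equiv), acetone, Ar, 0 °C to rt
Reagents that add atoms: chloromethyl methyl ether (compound 2), COCCl
Why: Williamson-type O-alkylation with one equivalent of weak base should take the 4-OH, which is para to the acetyl group and so the most acidic and least hindered phenol, while the 2-OH is tied up in the hydrogen bond to C=O and the 3-OH (meta to acetyl) stays protonated, the same order that rules the classical partial 4-O-alkylation of gallacetophenone.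

**Step 2**
Reactants: 3 1-[2,3-dihydroxy-4-(methoxymethoxy)phenyl]ethan-1-one
Product: 4 1-[2-hydroxy-3-methoxy-4-(methoxymethoxy)phenyl]ethan-1-one
Conditions: MeI (1.1 equiv), K2CO3 (1.1 equiv), acetone, 40 °C
Reagents that add atoms: iodomethane, CI
Why: Williamson etherification in which the chelated 2-OH is far less nucleophilic than the 3-OH, so that one equivalent of MeI should stop at the 3-methyl ether, and the MOM acetal is inert to carbonate.

**Step 3**
Reactants: 4 1-[2-hydroxy-3-methoxy-4-(methoxymethoxy)phenyl]ethan-1-one
Product: 5 1-[2-(benzyloxy)-3-methoxy-4-(methoxymethoxy)phenyl]ethan-1-one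
Conditions: BnBr (1.5 equiv), K2CO3 (2 equiv), Bu4NI (cat.), DMF, 70 °C
Reagents that add atoms: benzyl bromide, BrCc1ccccc1
Why: Williamson etherification under forcing conditions (polar aprotic solvent, heat, iodide catalysis) overcomes the chelation of the last phenol, and capping O2 (the later O5) is also needed to shut off the ordinary cyclodehydration that would lead to the 8-methoxy isomer.

**Step 4**
Reactants: 5 1-[2-(benzyloxy)-3-methoxy-4-(methoxymethoxy)phenyl]ethan-1-one; 6 methyl 4-(benzyloxy)benzoate
Product: 7 1-[2-(benzyloxy)-3-methoxy-4-(methoxymethoxy)phenyl]-3-[4-(benzyloxy)phenyl]propane-1,3-dione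
Conditions: NaH (2.5 equiv), THF, reflux; AcOH quench, 0 °C
Reagents that add atoms: none
Why: Crossed Claisen condensation: only ketone 5 can enolise, ester 6 cannot, and irreversible deprotonation of the 1,3-diketone by the excess hydride pulls the equilibrium to 7, with the aryl ethers and the MOM acetal untouched by the base and by the cold acetic acid quench.

**Step 5**
Reactants: 7 1-[2-(benzyloxy)-3-methoxy-4-(methoxymethoxy)phenyl]-3-[4-(benzyloxy)phenyl]propane-1,3-dione
Product: 8 5-(benzyloxy)-2-[4-(benzyloxy)phenyl]-6-methoxy-7-(methoxymethoxy)-4H-chromen-4-one (5,4'-di-O-benzyl-7-O-methoxymethylhispidulin)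
Conditions: undivided cell, BDD anode, Pt cathode, constant current 2 mA cm⁻², 2.1 F mol⁻¹, Bu4NBF4 (0.1 M), 2,6-lutidine (3 equiv), HFIP/CH2Cl2 1:1, 5 mM in 7, 20 °C
Reagents that add atoms: none
Why: Proposed new method: one-electron oxidation of the enol form of 7 at the anode should give a radical cation with its hole on the 5,6,7-trialkoxybenzoyl ring A, where the acyl carbon on C4a lowers the orbital that has weight on C4a/C5/C7/C8 and so favours the one that runs along the C6–C8a axis; the oxygen on C2 adds to C8a while lutidine takes its proton, and loss of a second electron and of H-8a rearomatises to 8, the protons leaving as H2 at the cathode. The closest known reaction types are the anodic dehydrogenative C–H/O–H lactonisation of biaryl-2-carboxylic acids to benzocoumarins and the oxidative (FeCl3-type) enol-O/aryl C–H closure of α-(alkoxyaryl) β-dicarbonyl compounds to benzofurans, but neither has been shown for an aroyl ring that closes to a 4-pyranone. Ring C closes in a 6-endo-trig mode with respect to the C4a–C8a bond, and it must do so from the open rotamer in which C4–C4a is s-cis to C2=C3, because in the hydrogen-bonded chelate the C2 oxygen faces O4 and points away from ring A; HFIP as hydrogen-bond donor and lutidine as proton acceptor are chosen to loosen that chelate. No stereocentre is formed. The step needs attack at C8a and not at the more electron-rich C8, and on ring A and not ring B: the tether reaches only C8a in a six-membered ring, the mirror closure of O4 onto C2'/C6' would hit a carbon meta to the single donor of ring B, and the benzyl cap on O5 rules out plain cyclodehydration. High dilution, the lutidine buffer (which also shields the MOM acetal from anodic acid) and a charge limit near 2 F mol⁻¹ are meant to hold back C3–C3 dimerisation, intermolecular coupling at C8 and further oxidation of 8.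

**Step 6**
Reactants: 8 5,4'-di-O-benzyl-7-O-methoxymethylhispidulin
Product: 9 5-(benzyloxy)-2-[4-(benzyloxy)phenyl]-7-hydroxy-6-methoxy-4H-chromen-4-one (5,4'-di-O-benzylhispidulin)
Conditions: conc. HCl (cat.), MeOH/CH2Cl2, 40 °C
Reagents that add atoms: none
Why: Acid-catalysed acetal exchange (MOM cleavage) proceeds through the oxocarbenium ion under conditions too mild for aryl benzyl or methyl ethers, the temperature being kept low because the 5-O-benzyl group peri to C4=O is the more acid-sensitive of the two.

**Step 7**
Reactants: 9 5,4'-di-O-benzylhispidulin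
Product: 10 5,4'-di-O-benzylhispidulin 7-(hydrogen sulfate), isolated as its sodium salt
Conditions: SO3·pyridine (4 equiv), pyridine, 40 °C; aq. NaHCO3; Sephadex LH-20 or C18
Reagents that add atoms: sulfur trioxide–pyridine complex, [O-]S(=O)(=O)[n+]1ccccc1
Why: O-Sulfation of a phenol with an amine–sulfur trioxide complex: the acidic 7-OH is the only free hydroxyl in 9, so no site selectivity is needed, and the basic medium and bicarbonate work-up keep the acid-labile aryl sulfate as its salt and remove pyridinium before the hydrogenolysis.

**Step 8**
Reactants: 10 5,4'-di-O-benzylhispidulin 7-(hydrogen sulfate)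
Product: 11 hispidulin 7-sulfate (5-hydroxy-2-(4-hydroxyphenyl)-6-methoxy-4-oxo-4H-chromen-7-yl hydrogen sulfate)
Conditions: H2 (1 atm), 10% Pd/C, MeOH/THF/H2O, rt (sodium salt); Dowex 50W (H+), 0 °C, freeze-drying
Reagents that add atoms: none
Why: Catalytic hydrogenolysis of the two aryl benzyl ethers at neutral pH leaves the aryl sulfate anion intact and should be much faster than saturation of the C2=C3 bond of the pyranone, and a short cold proton exchange then gives the hydrogen sulfate form.

**Compound list**
1 | gallacetophenone (2',3',4'-trihydroxyacetophenone) | CC(=O)c1ccc(O)c(O)c1O | starting material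
2 | chloromethyl methyl ether | COCCl | starting material
3 | 1-[2,3-dihydroxy-4-(methoxymethoxy)phenyl]ethan-1-one | CC(=O)c1ccc(OCOC)c(O)c1O | intermediate
4 | 1-[2-hydroxy-3-methoxy-4-(methoxymethoxy)phenyl]ethan-1-one | CC(=O)c1ccc(OCOC)c(OC)c1O | intermediate
5 | 1-[2-(benzyloxy)-3-methoxy-4-(methoxymethoxy)phenyl]ethan-1-one | CC(=O)c1ccc(OCOC)c(OC)c1OCc1ccccc1 | intermediate
6 | methyl 4-(benzyloxy)benzoate | COC(=O)c1ccc(OCc2ccccc2)cc1 | starting material
7 | 1-[2-(benzyloxy)-3-methoxy-4-(methoxymethoxy)phenyl]-3-[4-(benzyloxy)phenyl]propane-1,3-dione | COCOc1ccc(C(=O)CC(=O)c2ccc(OCc3ccccc3)cc2)c(OCc2ccccc2)c1OC | intermediate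
8 | 5,4'-di-O-benzyl-7-O-methoxymethylhispidulin | COCOc1cc2oc(-c3ccc(OCc4ccccc4)cc3)cc(=O)c2c(OCc2ccccc2)c1OC | intermediate
9 | 5,4'-di-O-benzylhispidulin | COc1c(O)cc2oc(-c3ccc(OCc4ccccc4)cc3)cc(=O)c2c1OCc1ccccc1 | intermediate
10 | 5,4'-di-O-benzylhispidulin 7-(hydrogen sulfate) | COc1c(OS(=O)(=O)O)cc2oc(-c3ccc(OCc4ccccc4)cc3)cc(=O)c2c1OCc1ccccc1 | intermediate
11 | hispidulin 7-sulfate | COc1c(OS(=O)(=O)O)cc2oc(-c3ccc(O)cc3)cc(=O)c2c1O | target

Total step count: 8
Longest linear sequence: 8 steps (1 to 11); ester 6 is bought.

**Steps most likely to fail**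

**Step 5.**
- The first electron may leave the enol/ring B half of the π-system instead of ring A. The diketonyl radical formed after proton loss can still add through oxygen to C8a, but it is more prone to C3–C3 dimerisation.
- The C6 methoxy group is flanked on both sides and twisted out of plane, so its para activation of C8a may be weak.
- The closure may then lose to intermolecular coupling or solvent capture at C8, or to oxidative loss of a benzyl or MOM group.
- Product 8 may itself be oxidised further, because its ring A then carries a fourth oxygen.
- The fallback uses known chemistry, sets out from 5 and comes back at 9.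
  - Ketone-directed iridium-catalysed ortho C–H borylation of 5 ([Ir(OMe)(cod)]2, AsPh3, B2pin2, octane, 120 °C) should put boron on the only C–H ortho to the acetyl group. It gives 1-[2-(benzyloxy)-3-methoxy-4-(methoxymethoxy)-6-(4,4,5,5-tetramethyl-1,3,2-dioxaborolan-2-yl)phenyl]ethan-1-one F1.
  - Mild oxidation (NaBO3·4H2O, THF/H2O, rt) converts it into 1-[2-(benzyloxy)-6-hydroxy-3-methoxy-4-(methoxymethoxy)phenyl]ethan-1-one F2.
  - Claisen condensation of F2 with ester 6 (NaH, 4 equiv, THF, reflux) gives 1-[2-(benzyloxy)-6-hydroxy-3-methoxy-4-(methoxymethoxy)phenyl]-3-[4-(benzyloxy)phenyl]propane-1,3-dione F3.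
  - HCl in MeOH/THF at 50 °C then brings about the classical cyclodehydration of the phenol oxygen onto C2 and removes the MOM group in the same pot, which gives 9.

**Step 8.**
- The hydrogenolysis may stall on an ionic, sparingly soluble substrate that can carry catalyst poisons over from the sulfation.
- Long exposure may slowly saturate C2=C3.
- The sulfate may be lost by hydrolysis once the medium turns acidic.
- The fallback sets out from 9, comes back at 11 and replaces steps 7 and 8.
  - The sulfate is introduced in a neutral, protected form. Treating 9 with 2,2,2-trichloroethyl chlorosulfate (Et3N, DMAP, THF, 0 °C to rt) gives the mixed diester 5,4'-di-O-benzylhispidulin 7-(2,2,2-trichloroethyl sulfate) F4, which can be purified on silica.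
  - Transfer hydrogenolysis (Pd/C, HCO2NH4, MeOH/THF, rt) then removes the trichloroethyl group by reductive elimination and both benzyl ethers in one buffered operation. It gives 11 as its ammonium salt, which is protonated as in step 8.

**Step 1.**
- Site selectivity between O4 and O3 may be poor with the very reactive MOMCl.
- Over-alkylation to the 3,4-bis-ether may occur, and the pyrogallol-type anion is open to air oxidation.
- The fallback sets out from 1 and comes back at 4. It separates O3 from O4 by the leaving-group ability of the two methyl ethers and not by the reactivity of the two free phenols.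
  - Methylation of both non-chelated phenols (MeI, 2.2 equiv, K2CO3, acetone, reflux) gives 2-hydroxy-3,4-dimethoxyacetophenone F5.
  - Sodium ethanethiolate in DMF at 100 °C should cleave only the 4-methyl ether, because SN2 dealkylation expels the phenoxide that is conjugated with the para acetyl group. It gives 2,4-dihydroxy-3-methoxyacetophenone F6.
  - In F6 the only non-chelated phenol is O4, so 2 with K2CO3 in acetone gives 4.

**Further compounds**
F1 | step 5 | 1-[2-(benzyloxy)-3-methoxy-4-(methoxymethoxy)-6-(4,4,5,5-tetramethyl-1,3,2-dioxaborolan-2-yl)phenyl]ethan-1-one | CC(=O)c1c(B2OC(C)(C)C(C)(C)O2)cc(OCOC)c(OC)c1OCc1ccccc1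
F2 | step 5 | 1-[2-(benzyloxy)-6-hydroxy-3-methoxy-4-(methoxymethoxy)phenyl]ethan-1-one | CC(=O)c1c(O)cc(OCOC)c(OC)c1OCc1ccccc1
F3 | step 5 | 1-[2-(benzyloxy)-6-hydroxy-3-methoxy-4-(methoxymethoxy)phenyl]-3-[4-(benzyloxy)phenyl]propane-1,3-dione | COCOc1cc(O)c(C(=O)CC(=O)c2ccc(OCc3ccccc3)cc2)c(OCc2ccccc2)c1OC
F4 | step 8 | 5,4'-di-O-benzylhispidulin 7-(2,2,2-trichloroethyl sulfate) | COc1c(OS(=O)(=O)OCC(Cl)(Cl)Cl)cc2oc(-c3ccc(OCc4ccccc4)cc3)cc(=O)c2c1OCc1ccccc1
F5 | step 1 | 2-hydroxy-3,4-dimethoxyacetophenone | CC(=O)c1ccc(OC)c(OC)c1O
F6 | step 1 | 2,4-dihydroxy-3-methoxyacetophenone | CC(=O)c1ccc(O)c(OC)c1O
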